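**Strategy.** The 14-membered carbocycle is closed last at the ring bond C10–C11 (15-oxabicyclo[10.2.1]pentadecane numbering) by an intramolecular B-alkyl Suzuki–Miyaura coupling. The step exploits the 1,1-disubstituted alkene C11(=CH2) lying between ring CH2 C10 and oxolane carbon C12: a vinyl group on the acetoxy carbinol C8 is hydroborated to the C10 borane, which couples with a 2-bromoalkene on the preformed cis-oxolane. One operation thus gives the macrocycle and the exocyclic methylene with all six stereocentres in place. The seco precursor comes from (R)-limonene (C4), a Sharpless epoxidation/Payne sequence (C7, C8), a first B-alkyl Suzuki union and a Shi epoxidation–cyclisation (C1, C2, oxolane).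

Key step: step 17

Remark on numbering: locants C1–C15 in the text follow the 15-oxabicyclo[10.2.1]pentadecane numbering of target 27.
Assumption: 2-bromoprop-2-enal (16) is taken as purchasable; it is otherwise one step from acrolein (Br2, then Et3N).

**Step 1**
Reactants: 1 (R)-(+)-limonene
Product: 3 (5R)-7,7-dimethoxy-5-(prop-1-en-2-yl)heptan-2-one, via methoxy hydroperoxide 2 (not isolated)
Conditions: O3 (1 equiv), CH2Cl2/MeOH, −78 °C; p-TsOH (cat.), rt; NaHCO3; Me2S
Reagents that add atoms: ozone [O-][O+]=O; methanol CO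
Why: Schreiber ozonolysis with terminal differentiation: ozone should attack the electron-richer trisubstituted ring alkene, methanol traps the ketone oxide, the free aldehyde is acetalised and Me2S then releases the ketone; the stereocentre (later C4) is untouched.

**Step 2**
Reactants: 3 (5R)-7,7-dimethoxy-5-(prop-1-en-2-yl)heptan-2-one
Product: 5 (5R)-7,7-dimethoxy-5-(prop-1-en-2-yl)hept-1-yne, via enol phosphate 4 (not isolated)
Conditions: LiN(i-Pr)2 (1.1 equiv), THF, −78 °C; ClP(O)(OEt)2; LiN(i-Pr)2 (2.3 equiv), −78 °C → rt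
Reagents that add atoms: none
Why: Negishi ketone-to-alkyne conversion: kinetic deprotonation at the methyl group, enol phosphate formation and base-induced β-elimination should give the terminal alkyne without touching the remote stereocentre.

**Step 3**
Reactants: 5 (5R)-7,7-dimethoxy-5-(prop-1-en-2-yl)hept-1-yne
Product: 7 (2E,6R)-8,8-dimethoxy-3-methyl-6-(prop-1-en-2-yl)oct-2-en-1-ol, via alkenylalane 6 (not isolated)
Conditions: Me3Al (3 equiv), Cp2ZrCl2 (0.2 equiv), H2O (1.5 equiv), CH2Cl2, −20 °C; then n-BuLi, (CH2O)n, THF, −78 °C → rt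
Reagents that add atoms: trimethylaluminium C[Al](C)C; formaldehyde (as paraformaldehyde) C=O
Why: Negishi zirconium-catalysed syn-carboalumination puts methyl on the internal and aluminium on the terminal alkyne carbon, and the derived alanate is hydroxymethylated with retention, so the (E)-trisubstituted allylic alcohol should form as a single geometric isomer.

**Step 4**
Reactants: 7 (2E,6R)-8,8-dimethoxy-3-methyl-6-(prop-1-en-2-yl)oct-2-en-1-ol
Product: 8 [(2R,3R)-3-[(3R)-5,5-dimethoxy-3-(prop-1-en-2-yl)pentyl]-3-methyloxiran-2-yl]methanol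
Conditions: Ti(Oi-Pr)4, D-(−)-DET, t-BuOOH, 4 Å MS, CH2Cl2, −20 °C
Reagents that add atoms: tert-butyl hydroperoxide CC(C)(C)OO
Why: Sharpless asymmetric epoxidation: D-(−)-tartrate should give the (2R,3R)-epoxide of this geraniol-type alcohol (mirror of the (2S,3S) series from L-(+)-tartrate), fixing the tertiary centre (later C7) under reagent control; the isopropenyl group has no directing hydroxyl and stays intact.

**Step 5**
Reactants: 8 [(2R,3R)-3-[(3R)-5,5-dimethoxy-3-(prop-1-en-2-yl)pentyl]-3-methyloxiran-2-yl]methanol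
Product: 10 (3S,4R,7R)-9,9-dimethoxy-4-methyl-7-(prop-1-en-2-yl)non-1-ene-3,4-diol, via terminal epoxide 9 (not isolated)
Conditions: Me3SI (5 equiv), n-BuLi (5 equiv), THF, −10 °C → rt
Reagents that add atoms: trimethylsulfonium iodide C[S+](C)C.[I-]
Why: Payne rearrangement (inversion at the secondary epoxide carbon) followed by opening of the more reactive terminal epoxide at CH2 by dimethylsulfonium methylide and loss of Me2S should give the vinyl carbinol; the tertiary centre keeps its Sharpless configuration, so the anti (3S,4R) diol results.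

**Step 6**
Reactants: 10 (3S,4R,7R)-9,9-dimethoxy-4-methyl-7-(prop-1-en-2-yl)non-1-ene-3,4-diol
Product: 11 (3S,4R,7R)-7-(3-hydroxyprop-1-en-2-yl)-9,9-dimethoxy-4-methylnon-1-ene-3,4-diol
Conditions: SeO2 (0.3 equiv), t-BuOOH, CH2Cl2, rt
Reagents that add atoms: selenium dioxide O=[Se]=O; tert-butyl hydroperoxide CC(C)(C)OO
Why: Sharpless catalytic SeO2 allylic oxidation (ene reaction, then [2,3]-shift) should hydroxylate the methyl group of the nucleophilic 1,1-disubstituted alkene (CH3 reacts before CH, so the stereocentre is kept) while the monosubstituted vinyl carbinol reacts far more slowly; any enal formed converges in step 7.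

**Step 7**
Reactants: 11 (3S,4R,7R)-7-(3-hydroxyprop-1-en-2-yl)-9,9-dimethoxy-4-methylnon-1-ene-3,4-diol
Product: 12 2-[(3R,6R,7S)-6,7-dihydroxy-1,1-dimethoxy-6-methylnon-8-en-3-yl]prop-2-enoic acid
Conditions: TEMPO (cat.), NaOCl (cat.), NaClO2, MeCN/phosphate buffer pH 6.7, 35 °C
Reagents that add atoms: sodium chlorite [Na+].[O-]Cl=O
Why: TEMPO/chlorite oxidation (Zhao variant of the Anelli and Pinnick oxidations) should take the primary allylic alcohol through the enal to the acid at near-neutral pH, which spares the dimethyl acetal, while the hindered secondary and tertiary alcohols react much more slowly.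

**Step 8**
Reactants: 12 2-[(3R,6R,7S)-6,7-dihydroxy-1,1-dimethoxy-6-methylnon-8-en-3-yl]prop-2-enoic acid
Product: 13 2-(trimethylsilyl)ethyl 2-[(3R,6R,7S)-6,7-dihydroxy-1,1-dimethoxy-6-methylnon-8-en-3-yl]prop-2-enoate
Conditions: Me3SiCH2CH2OH (5 equiv), EDC·HCl, DMAP (cat.), CH2Cl2, 0 °C → rt
Reagents that add atoms: 2-(trimethylsilyl)ethanol C[Si](C)(C)CCO
Why: Steglich esterification with excess primary alcohol should outcompete the hindered secondary and tertiary hydroxyls of the substrate; the ester later deactivates this alkene towards hydroboration and dioxirane.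

**Step 9**
Reactants: 13 2-(trimethylsilyl)ethyl 2-[(3R,6R,7S)-6,7-dihydroxy-1,1-dimethoxy-6-methylnon-8-en-3-yl]prop-2-enoate
Product: 14 2-(trimethylsilyl)ethyl 2-[(3R,6R,7S)-6,7-dihydroxy-6-methyl-1-oxonon-8-en-3-yl]prop-2-enoate
Conditions: AcOH/THF/H2O (3:1:1), rt
Reagents that add atoms: water O
Why: Mild acid hydrolysis should cleave the open-chain dimethyl acetal while the ester and the diol are inert; the stereocentre is β to the aldehyde and cannot epimerise by enolisation.

**Step 10**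
Reactants: 14 2-(trimethylsilyl)ethyl 2-[(3R,6R,7S)-6,7-dihydroxy-6-methyl-1-oxonon-8-en-3-yl]prop-2-enoate
Product: 15 2-(trimethylsilyl)ethyl 2-[(2Z,5R,8R,9S)-8,9-dihydroxy-2-iodo-8-methylundeca-2,10-dien-5-yl]prop-2-enoate
Conditions: EtPPh3I, n-BuLi, THF; I2, −78 °C; NaN(SiMe3)2, −20 °C; then 14, −78 °C → rt
Reagents that add atoms: ethyltriphenylphosphonium iodide CC[P+](c1ccccc1)(c1ccccc1)c1ccccc1.[I-]; iodine II
Why: Stork–Zhao Wittig olefination with the α-iodoethylidene ylide (used in excess to cover the two hydroxyls) should give the (Z)-2-iodoalkene under kinetic control, with iodine cis to the chain; the aldehyde reacts far faster than the ester at −78 °C.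

**Step 11**
Reactants: 16 2-bromoprop-2-enal
Product: 17 (±)-2-bromopenta-1,4-dien-3-ol
Conditions: CH2=CHMgBr, THF, −78 °C
Reagents that add atoms: vinylmagnesium bromide C=C[Mg]Br
Why: The Grignard reagent should add 1,2 to the enal to give the racemic divinyl-type carbinol.

**Step 12**
Reactants: 17 (±)-2-bromopenta-1,4-dien-3-ol
Product: 18 (3S)-2-bromopenta-1,4-dien-3-ol
Conditions: Ti(Oi-Pr)4, L-(+)-DIPT, t-BuOOH (0.6 equiv), 4 Å MS, CH2Cl2, −20 °C
Reagents that add atoms: none
Why: Sharpless kinetic resolution: with L-(+)-tartrate the (R)-enantiomer should be epoxidised at its unsubstituted vinyl group (the bromoalkene is too electron-poor), leaving the (S)-alcohol that carries the future C12 configuration.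

**Step 13**
Reactants: 18 (3S)-2-bromopenta-1,4-dien-3-ol
Product: 19 {[(3S)-2-bromopenta-1,4-dien-3-yl]oxy}triethylsilane
Conditions: Et3SiCl, imidazole, DMF, 0 °C
Reagents that add atoms: chlorotriethylsilane CC[Si](Cl)(CC)CC
Why: Standard silylation; the TES ether survives the basic steps that follow and falls off in the acid step that closes the oxolane.

**Step 14**
Reactants: 19 {[(3S)-2-bromopenta-1,4-dien-3-yl]oxy}triethylsilane; 15 2-(trimethylsilyl)ethyl 2-[(2Z,5R,8R,9S)-8,9-dihydroxy-2-iodo-8-methylundeca-2,10-dien-5-yl]prop-2-enoate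
Product: 21 2-(trimethylsilyl)ethyl 2-[(3S,6Z,9R,12R,13S)-2-bromo-12,13-dihydroxy-6,12-dimethyl-3-(triethylsilyloxy)pentadeca-1,6,14-trien-9-yl]prop-2-enoate, via alkylborane 20 (not isolated)
Conditions: 19 (1.6 equiv), 9-BBN (1.5 equiv), THF, 0 °C → rt; then 15, PdCl2(dppf) (10 mol %), AsPh3, Cs2CO3, DMF/THF/H2O, rt
Reagents that add atoms: none
Why: Intermolecular B-alkyl Suzuki–Miyaura coupling: 9-BBN should add only to the unhindered vinyl group of 19 (boron terminal), zerovalent palladium inserts into C–I much faster than into either C–Br at rt, and coupling proceeds with retention to give the (Z)-trisubstituted alkene; 9-BBN is limiting so no B–H reaches the alkenes of 15.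

**Step 15**
Reactants: 21 2-(trimethylsilyl)ethyl 2-[(3S,6Z,9R,12R,13S)-2-bromo-12,13-dihydroxy-6,12-dimethyl-3-(triethylsilyloxy)pentadeca-1,6,14-trien-9-yl]prop-2-enoate
Product: 22 2-(trimethylsilyl)ethyl 2-[(3S,6Z,9R,12R,13S)-13-acetoxy-2-bromo-12-hydroxy-6,12-dimethyl-3-(triethylsilyloxy)pentadeca-1,6,14-trien-9-yl]prop-2-enoate
Conditions: Ac2O, pyridine, DMAP (cat.), CH2Cl2, 0 °C
Reagents that add atoms: acetic anhydride CC(=O)OC(C)=O
Why: The secondary allylic hydroxyl should be acetylated selectively over the tertiary one; the step is placed after the palladium-mediated union so that no allylic acetate meets zerovalent palladium.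

**Step 16**
Reactants: 22 2-(trimethylsilyl)ethyl 2-[(3S,6Z,9R,12R,13S)-13-acetoxy-2-bromo-12-hydroxy-6,12-dimethyl-3-(triethylsilyloxy)pentadeca-1,6,14-trien-9-yl]prop-2-enoate
Product: 24 2-(trimethylsilyl)ethyl 2-[(1R,3R,6R,7S)-7-acetoxy-1-[(2R,5S)-5-(1-bromoethenyl)-2-methyloxolan-2-yl]-1,6-dihydroxy-6-methylnon-8-en-3-yl]prop-2-enoate, via epoxide 23 (not isolated)
Conditions: D-fructose-derived Shi ketone (0.3 equiv), KHSO5 (Oxone), K2CO3, Bu4NHSO4, MeCN/DMM/aq. Na2B4O7 buffer, 0 °C; then CSA (cat.), MeOH/CH2Cl2, 0 °C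
Reagents that add atoms: potassium peroxymonosulfate OOS(=O)(=O)[O-].[K+]
Why: Shi asymmetric epoxidation should hit the only electron-rich (trisubstituted) alkene on the face set by the chiral dioxirane (spiro transition state) to give the (6S,7R)-epoxide; acid then removes the TES group and the freed hydroxyl opens the epoxide 5-exo at the tertiary carbon with inversion, which sets C1 (R), keeps C2 (R) and gives the cis-2,5-disubstituted oxolane.

**Step 17**
Reactants: 24 2-(trimethylsilyl)ethyl 2-[(1R,3R,6R,7S)-7-acetoxy-1-[(2R,5S)-5-(1-bromoethenyl)-2-methyloxolan-2-yl]-1,6-dihydroxy-6-methylnon-8-en-3-yl]prop-2-enoate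
Product: 26 2-(trimethylsilyl)ethyl 2-[(1R,2R,4R,7R,8S,12S)-8-acetoxy-2,7-dihydroxy-1,7-dimethyl-11-methylidene-15-oxabicyclo[10.2.1]pentadecan-4-yl]prop-2-enoate, via alkylborane 25 (not isolated)
Conditions: 9-BBN (4 equiv), THF, 0 °C → rt; then slow addition to PdCl2(dppf) (20 mol %), AsPh3, Cs2CO3, DMF/THF/H2O, 45 °C, 1 mM
Reagents that add atoms: none
Why: 9-BBN should add to the only electron-neutral monosubstituted alkene (the C8 vinyl group) with boron on the terminal carbon, after which zerovalent palladium inserts into the C–Br bond, the base-activated alkylborate transmetalates and reductive elimination forms C10–C11. The closest known reaction type is the intramolecular B-alkyl Suzuki–Miyaura macrocyclisation. The 14-membered carbocycle of the 15-oxabicyclo[10.2.1] system closes by C(sp3)–C(sp2) reductive elimination from a 15-membered palladacycle, leaving the methylidene exocyclic. No stereocentre is formed; all six are carried in and none is epimerisable under the mildly basic conditions. The step needs chemoselective hydroboration and ring closure over oligomerisation: the conjugated acrylate and the bromoalkene are electronically deactivated towards 9-BBN, and high dilution with slow addition, helped by the cis-oxolane turn and the two fully substituted carbinol carbons, favours cyclisation.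

**Step 18**
Reactants: 26 2-(trimethylsilyl)ethyl 2-[(1R,2R,4R,7R,8S,12S)-8-acetoxy-2,7-dihydroxy-1,7-dimethyl-11-methylidene-15-oxabicyclo[10.2.1]pentadecan-4-yl]prop-2-enoate
Product: 27 target
Conditions: TBAF, THF, 0 °C → rt; aq. NH4Cl
Reagents that add atoms: none
Why: Fluoride-induced β-elimination of the 2-(trimethylsilyl)ethyl ester should free the acrylic acid without touching the acetate, the hydroxyls or the alkenes.

**Compound list**

1 | (R)-(+)-limonene | CC1=CC[C@@H](CC1)C(C)=C | starting material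
2 | (5R)-2-hydroperoxy-2,7,7-trimethoxy-5-(prop-1-en-2-yl)heptane (mixture at C2) | COC(OC)C[C@@H](CCC(C)(OC)OO)C(C)=C | intermediate
3 | (5R)-7,7-dimethoxy-5-(prop-1-en-2-yl)heptan-2-one | COC(OC)C[C@@H](CCC(C)=O)C(C)=C | intermediate
4 | diethyl (5R)-7,7-dimethoxy-5-(prop-1-en-2-yl)hept-1-en-2-yl phosphate | COC(OC)C[C@@H](CCC(=C)OP(=O)(OCC)OCC)C(C)=C | intermediate
5 | (5R)-7,7-dimethoxy-5-(prop-1-en-2-yl)hept-1-yne | COC(OC)C[C@@H](CCC#C)C(C)=C | intermediate
6 | [(1E,6R)-8,8-dimethoxy-2-methyl-6-(prop-1-en-2-yl)oct-1-en-1-yl]dimethylalane | COC(OC)C[C@@H](CC/C(C)=C/[Al](C)C)C(C)=C | intermediate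
7 | (2E,6R)-8,8-dimethoxy-3-methyl-6-(prop-1-en-2-yl)oct-2-en-1-ol | COC(OC)C[C@@H](CC/C(C)=C/CO)C(C)=C | intermediate
8 | [(2R,3R)-3-[(3R)-5,5-dimethoxy-3-(prop-1-en-2-yl)pentyl]-3-methyloxiran-2-yl]methanol | COC(OC)C[C@@H](CC[C@@]1(C)O[C@@H]1CO)C(C)=C | intermediate
9 | (2R,5R)-7,7-dimethoxy-2-[(2S)-oxiran-2-yl]-5-(prop-1-en-2-yl)heptan-2-ol | COC(OC)C[C@@H](CC[C@@](C)(O)[C@@H]1CO1)C(C)=C | intermediate
10 | (3S,4R,7R)-9,9-dimethoxy-4-methyl-7-(prop-1-en-2-yl)non-1-ene-3,4-diol | COC(OC)C[C@@H](CC[C@@](C)(O)[C@@H](O)C=C)C(C)=C | intermediate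
11 | (3S,4R,7R)-7-(3-hydroxyprop-1-en-2-yl)-9,9-dimethoxy-4-methylnon-1-ene-3,4-diol | COC(OC)C[C@@H](CC[C@@](C)(O)[C@@H](O)C=C)C(=C)CO | intermediate
12 | 2-[(3R,6R,7S)-6,7-dihydroxy-1,1-dimethoxy-6-methylnon-8-en-3-yl]prop-2-enoic acid | COC(OC)C[C@@H](CC[C@@](C)(O)[C@@H](O)C=C)C(=C)C(=O)O | intermediate
13 | 2-(trimethylsilyl)ethyl 2-[(3R,6R,7S)-6,7-dihydroxy-1,1-dimethoxy-6-methylnon-8-en-3-yl]prop-2-enoate | COC(OC)C[C@@H](CC[C@@](C)(O)[C@@H](O)C=C)C(=C)C(=O)OCC[Si](C)(C)C | intermediate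
14 | 2-(trimethylsilyl)ethyl 2-[(3R,6R,7S)-6,7-dihydroxy-6-methyl-1-oxonon-8-en-3-yl]prop-2-enoate | O=CC[C@@H](CC[C@@](C)(O)[C@@H](O)C=C)C(=C)C(=O)OCC[Si](C)(C)C | intermediate
15 | 2-(trimethylsilyl)ethyl 2-[(2Z,5R,8R,9S)-8,9-dihydroxy-2-iodo-8-methylundeca-2,10-dien-5-yl]prop-2-enoate | I/C(C)=C\C[C@@H](CC[C@@](C)(O)[C@@H](O)C=C)C(=C)C(=O)OCC[Si](C)(C)C | intermediate
16 | 2-bromoprop-2-enal (2-bromoacrolein) | C=C(Br)C=O | starting material
17 | (±)-2-bromopenta-1,4-dien-3-ol | C=CC(O)C(Br)=C | intermediate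
18 | (3S)-2-bromopenta-1,4-dien-3-ol | C=C[C@H](O)C(Br)=C | intermediate
19 | {[(3S)-2-bromopenta-1,4-dien-3-yl]oxy}triethylsilane | C=C[C@H](O[Si](CC)(CC)CC)C(Br)=C | intermediate
20 | 9-[(3S)-4-bromo-3-(triethylsilyloxy)pent-4-en-1-yl]-9-borabicyclo[3.3.1]nonane | C=C(Br)[C@@H](O[Si](CC)(CC)CC)CCB1C2CCCC1CCC2 | intermediate
21 | 2-(trimethylsilyl)ethyl 2-[(3S,6Z,9R,12R,13S)-2-bromo-12,13-dihydroxy-6,12-dimethyl-3-(triethylsilyloxy)pentadeca-1,6,14-trien-9-yl]prop-2-enoate | C=C(Br)[C@@H](O[Si](CC)(CC)CC)CC/C(C)=C\C[C@@H](CC[C@@](C)(O)[C@@H](O)C=C)C(=C)C(=O)OCC[Si](C)(C)C | intermediate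
22 | 2-(trimethylsilyl)ethyl 2-[(3S,6Z,9R,12R,13S)-13-acetoxy-2-bromo-12-hydroxy-6,12-dimethyl-3-(triethylsilyloxy)pentadeca-1,6,14-trien-9-yl]prop-2-enoate | C=C(Br)[C@@H](O[Si](CC)(CC)CC)CC/C(C)=C\C[C@@H](CC[C@@](C)(O)[C@@H](OC(C)=O)C=C)C(=C)C(=O)OCC[Si](C)(C)C | intermediate
23 | (6S,7R)-6,7-epoxide of 22: 2-(trimethylsilyl)ethyl 2-[(2R,5R,6S)-6-acetoxy-1-[(2R,3S)-3-[(3S)-4-bromo-3-(triethylsilyloxy)pent-4-en-1-yl]-3-methyloxiran-2-yl]-5-hydroxy-5-methyloct-7-en-2-yl]prop-2-enoate | C=C(Br)[C@@H](O[Si](CC)(CC)CC)CC[C@]1(C)O[C@@H]1C[C@@H](CC[C@@](C)(O)[C@@H](OC(C)=O)C=C)C(=C)C(=O)OCC[Si](C)(C)C | intermediate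
24 | 2-(trimethylsilyl)ethyl 2-[(1R,3R,6R,7S)-7-acetoxy-1-[(2R,5S)-5-(1-bromoethenyl)-2-methyloxolan-2-yl]-1,6-dihydroxy-6-methylnon-8-en-3-yl]prop-2-enoate | C=C(Br)[C@@H]1CC[C@@](C)(O1)[C@H](O)C[C@@H](CC[C@@](C)(O)[C@@H](OC(C)=O)C=C)C(=C)C(=O)OCC[Si](C)(C)C | intermediate
25 | B-alkyl-9-BBN adduct of 24 (boron on the terminal carbon of the former vinyl group; hydroxyls may be present as borinates) | C=C(Br)[C@@H]1CC[C@@](C)(O1)[C@H](O)C[C@@H](CC[C@@](C)(O)[C@@H](OC(C)=O)CCB2C3CCCC2CCC3)C(=C)C(=O)OCC[Si](C)(C)C | intermediate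
26 | 2-(trimethylsilyl)ethyl 2-[(1R,2R,4R,7R,8S,12S)-8-acetoxy-2,7-dihydroxy-1,7-dimethyl-11-methylidene-15-oxabicyclo[10.2.1]pentadecan-4-yl]prop-2-enoate | C=C(C(=O)OCC[Si](C)(C)C)[C@@H]1CC[C@@](C)(O)[C@@H](OC(C)=O)CCC(=C)[C@@H]2CC[C@@](C)(O2)[C@H](O)C1 | intermediate
27 | 2-[(1R,2R,4R,7R,8S,12S)-8-acetoxy-2,7-dihydroxy-1,7-dimethyl-11-methylidene-15-oxabicyclo[10.2.1]pentadecan-4-yl]prop-2-enoic acid | C=C(C(=O)O)[C@@H]1CC[C@@](C)(O)[C@@H](OC(C)=O)CCC(=C)[C@@H]2CC[C@@](C)(O2)[C@H](O)C1 | target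

**Step count.** Total: 18 steps. Longest linear sequence: 15 steps (steps 1–10 and 14–18); steps 11–13 make the C5 piece 19.

**Steps most likely to fail**

1. Step 17 (macrocyclisation). Intermolecular coupling may outrun ring closure, the alkylborane may protodeboronate or the alkylpalladium intermediate may undergo β-hydride elimination, and the aqueous base may start to hydrolyse the acetate. The fallback sets out from 24 and returns at 26 without boron or base in the ring-closing event. Hydroboration of 24 with 9-BBN and oxidation with NaBO3 should give the primary alcohol 2-(trimethylsilyl)ethyl 2-[(1R,3R,6R,7S)-7-acetoxy-1-[(2R,5S)-5-(1-bromoethenyl)-2-methyloxolan-2-yl]-1,6,9-trihydroxy-6-methylnonan-3-yl]prop-2-enoate F1. Treatment with I2, PPh3 and imidazole should convert only the primary hydroxyl into the iodide 2-(trimethylsilyl)ethyl 2-[(1R,3R,6R,7S)-7-acetoxy-1-[(2R,5S)-5-(1-bromoethenyl)-2-methyloxolan-2-yl]-1,6-dihydroxy-9-iodo-6-methylnonan-3-yl]prop-2-enoate F2. A nickel-catalysed reductive cross-electrophile coupling of the alkyl iodide with the bromoalkene (NiBr2(dme), 4,4'-di-tert-butyl-2,2'-bipyridine, Zn, NaI, DMA, high dilution) would then close the same C10–C11 bond and give 26.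

2. Step 16 (epoxidation and oxolane closure). The dioxirane may show poor facial selectivity on the Z-trisubstituted alkene of this chiral substrate, which would give the C1/C2 diastereomer. The fallback sets out from 22 and returns at 24 with a hydroxyl-directed, ligand-controlled epoxidation. PPTS in MeOH should remove the TES group to give the bishomoallylic alcohol 2-(trimethylsilyl)ethyl 2-[(3S,6Z,9R,12R,13S)-13-acetoxy-2-bromo-3,12-dihydroxy-6,12-dimethylpentadeca-1,6,14-trien-9-yl]prop-2-enoate F3. Epoxidation with Hf(Ot-Bu)4, a C2-symmetric bishydroxamic acid ligand of the matching hand and cumene hydroperoxide in toluene at 0 °C should give the (6S,7R)-epoxy alcohol of F3 F4, which cyclises with a trace of CSA to 24.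

3. Step 5 (Payne rearrangement and ylide homologation). Payne equilibration of the lithium alkoxide in THF towards the tertiary alkoxide and terminal epoxide may be too slow, so that the ylide decomposes before it can trap the terminal epoxide. The fallback sets out from 8 and returns at 10, running the rearrangement under aqueous conditions and isolating the terminal epoxide. NaOH in t-BuOH/H2O at 70 °C (Payne rearrangement, hydroxide opening at the primary carbon) should give (2S,3R,6R)-8,8-dimethoxy-3-methyl-6-(prop-1-en-2-yl)octane-1,2,3-triol F5. Selective primary tosylation (TsCl, Bu2SnO cat., Et3N) should give (2S,3R,6R)-2,3-dihydroxy-8,8-dimethoxy-3-methyl-6-(prop-1-en-2-yl)octyl 4-methylbenzenesulfonate F6. K2CO3 in MeOH closes this to the terminal epoxide 9, now isolated, and Me3SI/n-BuLi homologates it to 10.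

**Further compounds**

F1 | step 17 | 2-(trimethylsilyl)ethyl 2-[(1R,3R,6R,7S)-7-acetoxy-1-[(2R,5S)-5-(1-bromoethenyl)-2-methyloxolan-2-yl]-1,6,9-trihydroxy-6-methylnonan-3-yl]prop-2-enoate | C=C(Br)[C@@H]1CC[C@@](C)(O1)[C@H](O)C[C@@H](CC[C@@](C)(O)[C@@H](OC(C)=O)CCO)C(=C)C(=O)OCC[Si](C)(C)C
F2 | step 17 | 2-(trimethylsilyl)ethyl 2-[(1R,3R,6R,7S)-7-acetoxy-1-[(2R,5S)-5-(1-bromoethenyl)-2-methyloxolan-2-yl]-1,6-dihydroxy-9-iodo-6-methylnonan-3-yl]prop-2-enoate | C=C(Br)[C@@H]1CC[C@@](C)(O1)[C@H](O)C[C@@H](CC[C@@](C)(O)[C@@H](OC(C)=O)CCI)C(=C)C(=O)OCC[Si](C)(C)C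
F3 | step 16 | 2-(trimethylsilyl)ethyl 2-[(3S,6Z,9R,12R,13S)-13-acetoxy-2-bromo-3,12-dihydroxy-6,12-dimethylpentadeca-1,6,14-trien-9-yl]prop-2-enoate | C=C(Br)[C@@H](O)CC/C(C)=C\C[C@@H](CC[C@@](C)(O)[C@@H](OC(C)=O)C=C)C(=C)C(=O)OCC[Si](C)(C)C
F4 | step 16 | (6S,7R)-6,7-epoxide of F3 | C=C(Br)[C@@H](O)CC[C@]1(C)O[C@@H]1C[C@@H](CC[C@@](C)(O)[C@@H](OC(C)=O)C=C)C(=C)C(=O)OCC[Si](C)(C)C
F5 | step 5 | (2S,3R,6R)-8,8-dimethoxy-3-methyl-6-(prop-1-en-2-yl)octane-1,2,3-triol | COC(OC)C[C@@H](CC[C@@](C)(O)[C@@H](O)CO)C(C)=C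
F6 | step 5 | (2S,3R,6R)-2,3-dihydroxy-8,8-dimethoxy-3-methyl-6-(prop-1-en-2-yl)octyl 4-methylbenzenesulfonate | COC(OC)C[C@@H](CC[C@@](C)(O)[C@@H](O)COS(=O)(=O)c1ccc(C)cc1)C(C)=C
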